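## Retrosynthetic overview

1. The last events are α-methylenation of the C7 ketone (C17) and closure of the γ-lactone; C12 and C13 come from an Evans syn-aldol of a succinate imide with a C12 aldehyde.
2. The 6α-OH comes from β-face hydride reduction of a 6-keto-7-methoxy enone (a diosphenol ether), which is made from a ring B silyl enol ether by Rubottom oxidation and further oxidation.
3. Key step: a type 1 intramolecular Diels–Alder reaction (IMDA) of an acyclic (E)-2-methyl-enal / 2-silyloxydiene closes rings A and B at once and sets C5, C9 and C10 (two quaternary centres) from the single C1 carbinol stereocentre.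
4. The trienal comes from a Suzuki coupling (2-bromoalkene + (Z)-β-boryl enone), a CBS reduction (C1) and a vinyllithium / Weinreb amide union.
5. Ring order: rings A and B together (IMDA), lactone ring last.

Assumption: positions are cited in clerodane numbering (C1 bears the isobutyrate, C4=C18 and C8=C17 are the methylidenes, C19/C20 are the methyls on C5/C9, C11–C16 is the side chain), α/β as usually drawn with H-10 β; the target is taken exactly as the given SMILES, i.e. (1R,5R,6R,9R,10R,12R,13R).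

## Route

Step 1
Reactants: 1 tert-butyldimethyl(prop-2-yn-1-yloxy)silane
Product: 3 (E)-tert-butyl[(3-iodo-2-methylprop-2-en-1-yl)oxy]dimethylsilane, via alkenylalane 2 (not isolated)
Conditions: AlMe3 (2.5 equiv), Cp2ZrCl2 (0.25 equiv), CH2Cl2, 0 °C to rt; then I2, THF, −30 °C
Reagents that add atoms: trimethylaluminium C[Al](C)C; iodine [I][I]
Why: Negishi zirconium-catalysed carboalumination adds Me and Al syn across the alkyne with Me on the internal carbon, and iodinolysis of the C–Al bond goes with retention, fixing the E geometry that later becomes the C9 configuration.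

Step 2
Reactants: 4 N-methoxy-N-methylacetamide; 5 2,3-dibromoprop-1-ene
Product: 7 4-bromo-N-methoxy-N-methylpent-4-enamide, via lithium enolate 6 (not isolated)
Conditions: LiN(i-Pr)2 (1.05 equiv), THF, −78 °C; then 5, −78 to −20 °C
Reagents that add atoms: none
Why: Enolate alkylation (SN2) in which the amide enolate displaces only the allylic bromide while the vinylic bromide is inert.

Step 3
Reactants: 3 (E)-vinyl iodide; 7 4-bromo-N-methoxy-N-methylpent-4-enamide
Product: 9 (E)-7-bromo-1-(tert-butyldimethylsilyloxy)-2-methylocta-2,7-dien-4-one, via vinyllithium 8 (not isolated)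
Conditions: 3, t-BuLi (2.1 equiv), Et2O, −78 °C; then 7, −78 to 0 °C; H2O
Reagents that add atoms: none
Why: Lithium–iodine exchange proceeds with retention of alkene geometry, and the Weinreb ketone synthesis stops at the chelated tetrahedral adduct, so the enone forms without over-addition and the vinyl bromide is untouched at −78 °C.

Step 4
Reactants: 9 (E)-7-bromo-1-(tert-butyldimethylsilyloxy)-2-methylocta-2,7-dien-4-one
Product: 10 (2E,4R)-7-bromo-1-(tert-butyldimethylsilyloxy)-2-methylocta-2,7-dien-4-ol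
Conditions: (S)-Me-CBS oxazaborolidine C18H20BNO (0.2 equiv), catecholborane (1.5 equiv), toluene, −78 °C; then MeOH, H2O
Reagents that add atoms: none
Why: Corey–Bakshi–Shibata reduction with the alkenyl group as the large substituent delivers hydride to the Si face and sets the (R)-carbinol (clerodane C1), the only stereocentre of the acyclic precursor.

Step 5
Reactants: 11 pent-3-yn-2-one
Product: 12 (Z)-4-(4,4,5,5-tetramethyl-1,3,2-dioxaborolan-2-yl)pent-3-en-2-one
Conditions: B2pin2 (1.1 equiv), CuCl (3 mol %), NaOt-Bu (6 mol %), Xantphos (3 mol %), MeOH (2 equiv), THF, rt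
Reagents that add atoms: bis(pinacolato)diboron CC1(C)OB(OC1(C)C)B1OC(C)(C)C(C)(C)O1
Why: Copper-catalysed conjugate borylation (syn borylcupration, then protonation by MeOH) places boron at the β-carbon cis to the new hydrogen and therefore trans to the acyl group.

Step 6
Reactants: 10 (2E,4R)-7-bromo-1-(tert-butyldimethylsilyloxy)-2-methylocta-2,7-dien-4-ol; 12 (Z)-β-boryl enone
Product: 13 (3E,8R,9E)-11-(tert-butyldimethylsilyloxy)-8-hydroxy-4,10-dimethyl-5-methylideneundeca-3,9-dien-2-one
Conditions: PdCl2(dppf) (5 mol %), K3PO4 (3 equiv), THF/H2O 10:1, rt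
Reagents that add atoms: none
Why: Suzuki–Miyaura coupling goes with retention at both sp2 carbons, so the C4 chain ends up trans to the acetyl group across C5=C6 (the "outside" diene position needed for the IMDA).

Step 7
Reactants: 13 dienone alcohol
Product: 14 (2E,4R,8E)-1-(tert-butyldimethylsilyloxy)-2,8-dimethyl-7-methylidene-10-oxoundeca-2,8-dien-4-yl 2-methylpropanoate
Conditions: i-PrCOCl (1.5 equiv), pyridine, DMAP (0.1 equiv), CH2Cl2, 0 °C
Reagents that add atoms: isobutyryl chloride CC(C)C(Cl)=O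
Why: DMAP-catalysed acylation installs the final C1 isobutyrate directly, and doing it after step 6 means no allylic ester is ever exposed to zerovalent palladium.

Step 8
Reactants: 14 silyl ether isobutyrate
Product: 15 (2E,4R,8E)-1-hydroxy-2,8-dimethyl-7-methylidene-10-oxoundeca-2,8-dien-4-yl 2-methylpropanoate
Conditions: HF·pyridine, pyridine/THF, 0 °C
Reagents that add atoms: none
Why: Fluoride-mediated desilylation of the primary allylic TBS ether leaves the ester and dienone alone, and the E alkene keeps the new hydroxyl too far from the ester for acyl migration.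

Step 9
Reactants: 15 allylic alcohol
Product: 16 (2E,4R,8E)-2,8-dimethyl-7-methylidene-1,10-dioxoundeca-2,8-dien-4-yl 2-methylpropanoate
Conditions: MnO2 (activated, 15 equiv), CH2Cl2, rt
Reagents that add atoms: none
Why: MnO2 allylic oxidation gives the (E)-2-methyl enal (the dienophile) without touching the rest of the molecule or the alkene geometry.

Step 10
Reactants: 16 enal dienone
Product: 17 (2E,4R,8E)-10-(tert-butyldimethylsilyloxy)-2,8-dimethyl-7-methylidene-1-oxoundeca-2,8,10-trien-4-yl 2-methylpropanoate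
Conditions: TBSOTf (1.2 equiv), Et3N (2 equiv), CH2Cl2, −78 to 0 °C
Reagents that add atoms: tert-butyldimethylsilyl trifluoromethanesulfonate CC(C)(C)[Si](C)(C)OS(=O)(=O)C(F)(F)F
Why: Soft enolisation/silylation of the methyl ketone at its α′-methyl gives the cross-conjugated 2-silyloxydiene, while the enal has no α-hydrogen and is left as the dienophile.

Step 11
Reactants: 17 silyloxy trienal
Product: 18 trans-decalin cycloadduct aldehyde
Conditions: Me2AlCl (1.5 equiv), CH2Cl2 (0.005 M), −78 to −20 °C; aq. KNaC4H4O6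
Reagents that add atoms: none
Why: Lewis-acid-promoted type 1 intramolecular Diels–Alder reaction through a chair tether with the CHO endo and the tether exo gives the trans ring fusion (5α-Me, 10β-H); the E enal puts 9-Me α and 9-CHO β; 1,3-allylic strain between C1 and the cis C20 methyl keeps C1–H in the alkene plane so the diene adds anti to the ester, which becomes equatorial 1β; the regiochemistry is enforced by the tether.

Step 12
Reactants: 18 trans-decalin cycloadduct aldehyde
Product: 20 6β-hydroxy-7-ketone aldehyde, via silyloxy epoxide 19 (not isolated)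
Conditions: DMDO (1.1 equiv), acetone/CH2Cl2, −78 to −30 °C; then 0.1 M HCl, THF/H2O, 0 °C
Reagents that add atoms: dimethyldioxirane CC1(C)OO1
Why: Rubottom oxidation, in which the silyl enol ether is by far the most electron-rich alkene and is epoxidised from the open β face (anti to both axial methyls); the C6 configuration formed here is erased in step 13.

Step 13
Reactants: 20 6β-hydroxy-7-ketone aldehyde
Product: 22 diosphenol aldehyde (7-hydroxy-7-en-6-one), via 6,7-diketone 21 (not isolated)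
Conditions: Dess–Martin periodinane (1.5 equiv), CH2Cl2, rt; silica gel
Reagents that add atoms: none
Why: Dess–Martin oxidation of the α-ketol gives the α-diketone, which can enolise only toward C8 (C5 is quaternary) and so tautomerises to the diosphenol with the ketone at C6.

Step 14
Reactants: 22 diosphenol aldehyde
Product: 23 diosphenol methyl ether aldehyde (7-methoxy-7-en-6-one)
Conditions: Me2SO4 (1.5 equiv), K2CO3 (2 equiv), acetone, rt
Reagents that add atoms: dimethyl sulfate COS(=O)(=O)OC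
Why: O-alkylation of the acidic enol with a hard methylating agent gives the 2-methoxy enone, which protects C7 as an acid-stable enol ether until the C6 ketone has been reduced.

Step 15
Reactants: 23 diosphenol methyl ether aldehyde
Product: 25 C12 aldehyde, via methyl enol ether 24 (not isolated)
Conditions: Ph3P(CH2OMe)Cl (1.5 equiv), NaN(SiMe3)2 (1.4 equiv), THF, 0 °C; then 23, 0 °C to rt; then 2 M aq. HCl/THF 1:5, rt
Reagents that add atoms: (methoxymethyl)triphenylphosphonium chloride COC[P+](c1ccccc1)(c1ccccc1)c1ccccc1.[Cl-]; water O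
Why: Wittig one-carbon homologation at the aldehyde (the C6 enone carbonyl next to quaternary C5 does not react), then mild hydrolysis of the simple enol ether, which is far faster than protonation of the conjugated 7-methoxy enone or of the C4 methylidene.

Step 16
Reactants: 26 (S)-4-benzyl-1,3-oxazolidin-2-one; 27 4-tert-butoxy-4-oxobutanoic acid
Product: 29 tert-butyl 4-[(4S)-4-benzyl-2-oxo-1,3-oxazolidin-3-yl]-4-oxobutanoate, via mixed pivalic anhydride 28 (not isolated)
Conditions: 27, t-BuCOCl (1.05 equiv), Et3N (2.2 equiv), THF, −20 °C; then LiCl (1.1 equiv), 26, rt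
Reagents that add atoms: none
Why: Mixed-anhydride N-acylation of the oxazolidinone, where the hindered pivaloyl carbonyl is not attacked and the tert-butyl ester prevents later lactonisation of the aldolate.

Step 17
Reactants: 25 C12 aldehyde; 29 succinate imide (1.3 equiv)
Product: 31 syn-aldol adduct, via boron enolate 30 (not isolated)
Conditions: 29, Bu2BOTf (1.2 equiv per 29), i-Pr2NEt (1.4 equiv per 29), CH2Cl2, −78 to 0 °C; then 25, −78 to 0 °C; pH 7 buffer/MeOH, 30% H2O2, 0 °C
Reagents that add atoms: none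
Why: Evans syn-aldol reaction, in which the (Z)-boron enolate reacts through a Zimmerman–Traxler chair with the face set by the (S)-benzyl auxiliary, giving the 12R carbinol and the C13 centre with the target geometry (13S while C16 is the imide carbonyl, 13R once it is CH2O).

Step 18
Reactants: 31 syn-aldol adduct
Product: 32 12-O-tigloyl aldol imide
Conditions: tigloyl chloride (3 equiv), pyridine, DMAP (0.2 equiv), CH2Cl2, 0 °C to rt
Reagents that add atoms: tigloyl chloride C/C=C(\C)C(Cl)=O
Why: DMAP-catalysed esterification under weakly basic conditions installs the (E)-2-methylbut-2-enoate without deconjugation and caps O12 so that only O16 can lactonise later.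

Step 19
Reactants: 32 12-O-tigloyl aldol imide
Product: 34 6α,16-diol enol ether tert-butyl ester, via keto alcohol 33 (not isolated)
Conditions: LiBH4 (3 equiv), MeOH (3 equiv), THF, −10 to 0 °C; acetone, then H2O
Reagents that add atoms: none
Why: Chemoselective hydride reduction in which the imide is cleaved to the C16 primary alcohol faster than the hindered esters react, and the C6 enone carbonyl is reduced 1,2 by axial attack from the β face (anti to the adjacent axial C19 methyl), setting the equatorial 6α-OH.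

Step 20
Reactants: 34 6α,16-diol enol ether tert-butyl ester
Product: 36 17-nor ketol lactone, via hydroxy keto ester 35 (not isolated)
Conditions: CSA (0.2 equiv), CH2Cl2, H2O (2 equiv), rt to 35 °C
Reagents that add atoms: water O
Why: Mild acid first hydrolyses the now non-conjugated C7 methyl enol ether to the ketone, then catalyses intramolecular transesterification of the γ-hydroxy tert-butyl ester to the γ-lactone; strong acid is avoided because of the C4 methylidene next to quaternary C5.

Step 21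
Reactants: 36 17-nor ketol lactone
Product: 38 CNP0148909.1, via Mannich base 37 (not isolated)
Conditions: (CH2O)n (5 equiv), i-Pr2NH·CF3CO2H (1 equiv), CF3CO2H (0.1 equiv), THF, 65 °C
Reagents that add atoms: paraformaldehyde (as formaldehyde) C=O
Why: Direct Mannich α-methylenation, where C8 is the only α-CH2 of the ketone, the iminium adds there and the amine is eliminated to the exocyclic enone, which cannot isomerise into the ring because C9 is quaternary.

## Compound list

1 | tert-butyldimethyl(prop-2-yn-1-yloxy)silane | C#CCO[Si](C)(C)C(C)(C)C | starting material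
2 | dimethyl[(E)-3-(tert-butyldimethylsilyloxy)-2-methylprop-1-en-1-yl]alane | C[Al](C)/C=C(\C)CO[Si](C)(C)C(C)(C)C | intermediate (not isolated)
3 | (E)-tert-butyl[(3-iodo-2-methylprop-2-en-1-yl)oxy]dimethylsilane | I/C=C(\C)CO[Si](C)(C)C(C)(C)C | intermediate
4 | N-methoxy-N-methylacetamide | CC(=O)N(C)OC | starting material
5 | 2,3-dibromoprop-1-ene | C=C(Br)CBr | starting material
6 | lithium 1-[methoxy(methyl)amino]ethen-1-olate (enolate of 4) | [Li]OC(=C)N(C)OC | intermediate (not isolated)
7 | 4-bromo-N-methoxy-N-methylpent-4-enamide | C=C(Br)CCC(=O)N(C)OC | intermediate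
8 | [(E)-3-(tert-butyldimethylsilyloxy)-2-methylprop-1-en-1-yl]lithium | [Li]/C=C(\C)CO[Si](C)(C)C(C)(C)C | intermediate (not isolated)
9 | (E)-7-bromo-1-(tert-butyldimethylsilyloxy)-2-methylocta-2,7-dien-4-one | C=C(Br)CCC(=O)/C=C(\C)CO[Si](C)(C)C(C)(C)C | intermediate
10 | (2E,4R)-7-bromo-1-(tert-butyldimethylsilyloxy)-2-methylocta-2,7-dien-4-ol | C=C(Br)CC[C@@H](O)/C=C(\C)CO[Si](C)(C)C(C)(C)C | intermediate
11 | pent-3-yn-2-one | CC#CC(C)=O | starting material
12 | (Z)-4-(4,4,5,5-tetramethyl-1,3,2-dioxaborolan-2-yl)pent-3-en-2-one | CC(=O)/C=C(\C)B1OC(C)(C)C(C)(C)O1 | intermediate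
13 | (3E,8R,9E)-11-(tert-butyldimethylsilyloxy)-8-hydroxy-4,10-dimethyl-5-methylideneundeca-3,9-dien-2-one | C=C(CC[C@@H](O)/C=C(\C)CO[Si](C)(C)C(C)(C)C)/C(C)=C/C(C)=O | intermediate
14 | (2E,4R,8E)-1-(tert-butyldimethylsilyloxy)-2,8-dimethyl-7-methylidene-10-oxoundeca-2,8-dien-4-yl 2-methylpropanoate | C=C(CC[C@@H](OC(=O)C(C)C)/C=C(\C)CO[Si](C)(C)C(C)(C)C)/C(C)=C/C(C)=O | intermediate
15 | (2E,4R,8E)-1-hydroxy-2,8-dimethyl-7-methylidene-10-oxoundeca-2,8-dien-4-yl 2-methylpropanoate | C=C(CC[C@@H](OC(=O)C(C)C)/C=C(\C)CO)/C(C)=C/C(C)=O | intermediate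
16 | (2E,4R,8E)-2,8-dimethyl-7-methylidene-1,10-dioxoundeca-2,8-dien-4-yl 2-methylpropanoate | C=C(CC[C@@H](OC(=O)C(C)C)/C=C(\C)C=O)/C(C)=C/C(C)=O | intermediate
17 | (2E,4R,8E)-10-(tert-butyldimethylsilyloxy)-2,8-dimethyl-7-methylidene-1-oxoundeca-2,8,10-trien-4-yl 2-methylpropanoate | C=C(CC[C@@H](OC(=O)C(C)C)/C=C(\C)C=O)/C(C)=C/C(=C)O[Si](C)(C)C(C)(C)C | intermediate
18 | cycloadduct: 7-(tert-butyldimethylsilyloxy)-1β-isobutyryloxy-11-oxo-12,13,14,15,16-pentanorcleroda-4(18),6-diene; 5α-Me, 9α-Me, 9β-CHO, 10β-H, trans-fused | C=C1CC[C@@H](OC(=O)C(C)C)[C@H]2[C@@]1(C)C=C(O[Si](C)(C)C(C)(C)C)C[C@]2(C)C=O | intermediate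
19 | 6β,7β-epoxide of 18 (7α-OTBS) | C=C1CC[C@@H](OC(=O)C(C)C)[C@H]2[C@@]1(C)[C@@H]3O[C@]3(O[Si](C)(C)C(C)(C)C)C[C@]2(C)C=O | intermediate (not isolated)
20 | 6β-hydroxy-1β-isobutyryloxy-7,11-dioxo-12,13,14,15,16-pentanorclerod-4(18)-ene | C=C1CC[C@@H](OC(=O)C(C)C)[C@H]2[C@@]1(C)[C@H](O)C(=O)C[C@]2(C)C=O | intermediate
21 | 1β-isobutyryloxy-6,7,11-trioxo-12,13,14,15,16-pentanorclerod-4(18)-ene | C=C1CC[C@@H](OC(=O)C(C)C)[C@H]2[C@@]1(C)C(=O)C(=O)C[C@]2(C)C=O | intermediate (not isolated)
22 | 7-hydroxy-1β-isobutyryloxy-6,11-dioxo-12,13,14,15,16-pentanorcleroda-4(18),7-diene (diosphenol) | C=C1CC[C@@H](OC(=O)C(C)C)[C@H]2[C@@]1(C)C(=O)C(O)=C[C@]2(C)C=O | intermediate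
23 | 1β-isobutyryloxy-7-methoxy-6,11-dioxo-12,13,14,15,16-pentanorcleroda-4(18),7-diene | C=C1CC[C@@H](OC(=O)C(C)C)[C@H]2[C@@]1(C)C(=O)C(OC)=C[C@]2(C)C=O | intermediate
24 | 1β-isobutyryloxy-7,12-dimethoxy-13,14,15,16-tetranorcleroda-4(18),7,11-trien-6-one (E/Z mixture at C11=C12) | C=C1CC[C@@H](OC(=O)C(C)C)[C@H]2[C@@]1(C)C(=O)C(OC)=C[C@]2(C)C=COC | intermediate (not isolated)
25 | 1β-isobutyryloxy-7-methoxy-6,12-dioxo-13,14,15,16-tetranorcleroda-4(18),7-diene (C12 aldehyde) | C=C1CC[C@@H](OC(=O)C(C)C)[C@H]2[C@@]1(C)C(=O)C(OC)=C[C@]2(C)CC=O | intermediate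
26 | (S)-4-benzyl-1,3-oxazolidin-2-one | O=C1N[C@@H](Cc2ccccc2)CO1 | starting material
27 | 4-tert-butoxy-4-oxobutanoic acid | CC(C)(C)OC(=O)CCC(=O)O | starting material
28 | 4-tert-butoxy-4-oxobutanoic pivalic anhydride | CC(C)(C)OC(=O)CCC(=O)OC(=O)C(C)(C)C | intermediate (not isolated)
29 | tert-butyl 4-[(4S)-4-benzyl-2-oxo-1,3-oxazolidin-3-yl]-4-oxobutanoate | CC(C)(C)OC(=O)CCC(=O)N1C(=O)OC[C@@H]1Cc1ccccc1 | intermediate
30 | (Z)-dibutylboron enolate of 29 | CC(C)(C)OC(=O)C/C=C(\OB(CCCC)CCCC)N1C(=O)OC[C@@H]1Cc1ccccc1 | intermediate (not isolated)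
31 | aldol adduct: (12R,13S)-12-hydroxy, C13 bearing CH2CO2t-Bu and the C16 acyl oxazolidinone, on the 1β-isobutyryloxy-7-methoxy-6-oxo-cleroda-4(18),7-diene core | C=C1CC[C@@H](OC(=O)C(C)C)[C@H]2[C@@]1(C)C(=O)C(OC)=C[C@]2(C)C[C@@H](O)[C@H](CC(=O)OC(C)(C)C)C(=O)N1C(=O)OC[C@@H]1Cc1ccccc1 | intermediate
32 | 12-O-[(E)-2-methylbut-2-enoyl] derivative of 31 | C=C1CC[C@@H](OC(=O)C(C)C)[C@H]2[C@@]1(C)C(=O)C(OC)=C[C@]2(C)C[C@@H](OC(=O)/C(C)=C/C)[C@H](CC(=O)OC(C)(C)C)C(=O)N1C(=O)OC[C@@H]1Cc1ccccc1 | intermediate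
33 | (12R,13R)-16-hydroxy-6-oxo tert-butyl ester (imide reduced, C6 ketone intact) | C=C1CC[C@@H](OC(=O)C(C)C)[C@H]2[C@@]1(C)C(=O)C(OC)=C[C@]2(C)C[C@@H](OC(=O)/C(C)=C/C)[C@H](CC(=O)OC(C)(C)C)CO | intermediate (not isolated)
34 | tert-butyl (12R,13R)-6α,16-dihydroxy-1β-isobutyryloxy-7-methoxy-12-tigloyloxycleroda-4(18),7-dien-15-oate | C=C1CC[C@@H](OC(=O)C(C)C)[C@H]2[C@@]1(C)[C@@H](O)C(OC)=C[C@]2(C)C[C@@H](OC(=O)/C(C)=C/C)[C@H](CC(=O)OC(C)(C)C)CO | intermediate
35 | tert-butyl (12R,13R)-6α,16-dihydroxy-1β-isobutyryloxy-7-oxo-12-tigloyloxyclerod-4(18)-en-15-oate | C=C1CC[C@@H](OC(=O)C(C)C)[C@H]2[C@@]1(C)[C@@H](O)C(=O)C[C@]2(C)C[C@@H](OC(=O)/C(C)=C/C)[C@H](CC(=O)OC(C)(C)C)CO | intermediate (not isolated)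
36 | (12R,13R)-6α-hydroxy-1β-isobutyryloxy-7-oxo-12-tigloyloxy-17-norclerod-4(18)-en-15,16-olide | C=C1CC[C@@H](OC(=O)C(C)C)[C@H]2[C@@]1(C)[C@@H](O)C(=O)C[C@]2(C)C[C@@H](OC(=O)/C(C)=C/C)[C@H]1COC(=O)C1 | intermediate
37 | 8-[(diisopropylamino)methyl] derivative of 36 (C8 configuration unassigned) | C=C1CC[C@@H](OC(=O)C(C)C)[C@H]2[C@@]1(C)[C@@H](O)C(=O)C(CN(C(C)C)C(C)C)[C@]2(C)C[C@@H](OC(=O)/C(C)=C/C)[C@H]1COC(=O)C1 | intermediate (not isolated)
38 | CNP0148909.1: (1R,5R,6R,9R,10R,12R,13R)-6-hydroxy-1-isobutyryloxy-7-oxo-12-tigloyloxycleroda-4(18),8(17)-dien-15,16-olide | C=C1CC[C@@H](OC(=O)C(C)C)[C@H]2[C@@]1(C)[C@@H](O)C(=O)C(=C)[C@]2(C)C[C@@H](OC(=O)/C(C)=C/C)[C@H]1COC(=O)C1 | target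

## Step count and risks

Total step count: 21 (steps 1, 2, 5 and 16 prepare side fragments). Longest linear sequence: 18 steps (1 → 3 → 9 → 10 → 13 → … → 38; the branch from 4 is equally long).

Three steps most likely to fail:

Step 11 (the IMDA of 17). The diene terminus carries a Z-methyl, the tether forces a regiochemistry opposite to the normal preference of a 2-silyloxydiene, and the silyl enol ether can be consumed by aldol-type chemistry with the Lewis-acid-complexed aldehyde. The fallback sets out from 16 and comes back at 20, and it replaces the aldehyde–Lewis acid pair by a cationic dienophile. 16 is treated with 1,2-bis(trimethylsilyloxy)ethane and catalytic TMSOTf (CH2Cl2, −78 °C) to give the 2-alkenyl-1,3-dioxolane F1. TBSOTf/Et3N then gives the silyloxy triene acetal F2. Catalytic TMSOTf at −78 °C opens the dioxolane to an alkoxyallyl cation, which undergoes a Gassman-type ionic Diels–Alder reaction through the same chair, exo-tether transition state and recloses to the cycloadduct acetal F3. DMDO followed by mild acid gives the ketol acetal F4, and hydrolysis of the dioxolane (aq. HCl, acetone) rejoins the route at 20.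

Step 19 (LiBH4 on 32). Two reductions must run in the presence of a β-acyloxy imide (risk of tiglate elimination or 1,3-acyl shift) and three other esters. The fallback sets out from 31 and comes back at 36, and it reverses the order of esterification and reduction so that no β-acyloxy carbonyl compound meets hydride. TESOTf/2,6-lutidine converts 31 into the triethylsilyl ether F5. LiBH4/MeOH gives the 6α,16-diol F6. CSA in wet CH2Cl2 gives the silylated ketol lactone F7. Buffered HF·pyridine frees the C12 alcohol F8 without equilibrating the lactone. Tigloyl chloride/pyridine/DMAP at 0 °C then acylates the unhindered C12 hydroxyl in preference to the neopentyl, hydrogen-bonded C6 hydroxyl, giving 36.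

Step 21 (methylenation of 36). C8 is a neopentyl position next to quaternary C9, and the reaction is run on the complete molecule under weakly acidic conditions at 65 °C. The fallback sets out from 34 and comes back at 38, and it uses the C7 methyl enol ether as a regiodefined nucleophile before it is hydrolysed. Dimethylmethyleneammonium iodide (CH2Cl2, rt) attacks C8 of 34 and gives the Mannich base F9, the O-methyl group leaving as iodomethane. Exhaustive methylation with MeI gives the ammonium iodide F10. NaHCO3 then brings about Hofmann-type elimination to the enone hydroxy ester F11, and CSA-catalysed lactonisation as in step 20 gives 38.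

## Further compounds

F1 | step 11 | 1,3-dioxolane (ethylene acetal) of the enal carbon of 16 | C=C(CC[C@@H](OC(=O)C(C)C)/C=C(\C)C1OCCO1)/C(C)=C/C(C)=O
F2 | step 11 | tert-butyldimethylsilyl dienol ether of F1 | C=C(CC[C@@H](OC(=O)C(C)C)/C=C(\C)C1OCCO1)/C(C)=C/C(=C)O[Si](C)(C)C(C)(C)C
F3 | step 11 | cycloadduct acetal (18 with C11 as 1,3-dioxolan-2-yl) | C=C1CC[C@@H](OC(=O)C(C)C)[C@H]2[C@@]1(C)C=C(O[Si](C)(C)C(C)(C)C)C[C@]2(C)C1OCCO1
F4 | step 11 | ketol acetal (20 with C11 as 1,3-dioxolan-2-yl) | C=C1CC[C@@H](OC(=O)C(C)C)[C@H]2[C@@]1(C)[C@H](O)C(=O)C[C@]2(C)C1OCCO1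
F5 | step 19 | 12-O-triethylsilyl ether of 31 | C=C1CC[C@@H](OC(=O)C(C)C)[C@H]2[C@@]1(C)C(=O)C(OC)=C[C@]2(C)C[C@@H](O[Si](CC)(CC)CC)[C@H](CC(=O)OC(C)(C)C)C(=O)N1C(=O)OC[C@@H]1Cc1ccccc1
F6 | step 19 | 6α,16-diol enol ether tert-butyl ester with 12-O-triethylsilyl | C=C1CC[C@@H](OC(=O)C(C)C)[C@H]2[C@@]1(C)[C@@H](O)C(OC)=C[C@]2(C)C[C@@H](O[Si](CC)(CC)CC)[C@H](CC(=O)OC(C)(C)C)CO
F7 | step 19 | 12-O-triethylsilyl 6α-hydroxy-7-oxo-17-nor lactone | C=C1CC[C@@H](OC(=O)C(C)C)[C@H]2[C@@]1(C)[C@@H](O)C(=O)C[C@]2(C)C[C@@H](O[Si](CC)(CC)CC)[C@H]1COC(=O)C1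
F8 | step 19 | 6α,12-dihydroxy-7-oxo-17-nor lactone | C=C1CC[C@@H](OC(=O)C(C)C)[C@H]2[C@@]1(C)[C@@H](O)C(=O)C[C@]2(C)C[C@@H](O)[C@H]1COC(=O)C1
F9 | step 21 | 8-[(dimethylamino)methyl]-6α,16-dihydroxy-7-oxo tert-butyl ester (C8 configuration unassigned) | C=C1CC[C@@H](OC(=O)C(C)C)[C@H]2[C@@]1(C)[C@@H](O)C(=O)C(CN(C)C)[C@]2(C)C[C@@H](OC(=O)/C(C)=C/C)[C@H](CC(=O)OC(C)(C)C)CO
F10 | step 21 | trimethylammonium iodide of F9 | C=C1CC[C@@H](OC(=O)C(C)C)[C@H]2[C@@]1(C)[C@@H](O)C(=O)C(C[N+](C)(C)C)[C@]2(C)C[C@@H](OC(=O)/C(C)=C/C)[C@H](CC(=O)OC(C)(C)C)CO.[I-]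
F11 | step 21 | 6α,16-dihydroxy-7-oxo-cleroda-4(18),8(17)-diene tert-butyl ester (enone hydroxy ester) | C=C1CC[C@@H](OC(=O)C(C)C)[C@H]2[C@@]1(C)[C@@H](O)C(=O)C(=C)[C@]2(C)C[C@@H](OC(=O)/C(C)=C/C)[C@H](CC(=O)OC(C)(C)C)CO
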